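(The rate constants are assumed; what happens was integrated by code.)

As planner of the next run I had to say what to change in this flask. Substrate takes up dissolved gas on the catalyst to give target, target and its isomer interconvert on the same catalyst, dissolved gas also decomposes, and the held gas phase feeds the solution.

substrate 0.050 M; gas phase 30 mM (held); catalyst 0.13 mol%; time 2.0 h

- south: doubling the amount of catalyst, all else as stated
- north: doubling the saturation concentration of gas phase, all else as stated
- north-west: doubling the transfer coefficient of step 1, all else as stated

1. target at 2.0 h, in percent of the substrate charged
2. the change that raises the amount of target at 2.0 h, in percent of the substrate charged most ("none" if none brings more than 2 percentage points) (south / north / north-west / none)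
3. amount of target at 2.0 h, in percent of the substrate charged, after north

- at the start none of the gas is dissolved
- run time (flask): 2.0 h

    gas phase ⇌ dissolved gas, rate k1*(csat - [dissolved gas]) (k1 = 0.019 s⁻¹, csat = 30 mM)
    substrate + dissolved gas + catalyst → catalyst + target (k2 = 190 L² mol⁻² s⁻¹)
    target + catalyst ⇌ isomer of the product + catalyst, rate k3*[catalyst]*[target] forward; the back reaction follows from the equilibrium constant (K3 = 0.22, k3 = 1.1 L mol⁻¹ s⁻¹)
    dissolved gas → decomposed reagent (k4 = 4.4 × 10⁻⁴ s⁻¹)

I asked first where the flask must end. Target and isomer share what has reacted according to the equilibrium constant 0.22, so target ends at 82.0% of it.

Then I asked how fast. With the solution saturated and the substrate as charged, reaction and decomposition together take 1.90 mM min⁻¹, and transfer can deliver 34.2 mM min⁻¹, far faster, so the solution stays near 30 mM and north-west promises little. Substrate therefore falls pseudo-first-order. I carried its rate constant, the substrate clock κ, which is the step-2 constant times the catalyst concentration times the saturation concentration: 1.33 h⁻¹.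

Over 2.0 h the clock leaves 6.94% of the substrate. I therefore put target between 76.3%, with isomer fully caught up, and 93.1%, with no isomer formed. South and north each double κ, leaving 0.482%, which puts the low end of my estimate for target at 81.6%. But south also speeds the step to isomer, whose forward half-life alone, as charged, is 2.7 h, and north does not, so I chose north.

The forecast gave 78.5% (range 76% to 81%), a single value inside my bracket. It also chose north, with 83.5% (range 81% to 86%), holding that “Gas transfer is fast compared with its consumption”.

The simulation of the flask gave 78.8% and 83.6% after north. The gains were 4.9 percentage points for north, 3.1 points for south and 0.28 points for north-west. The flask kept 7.7% of its substrate, against the clock's 6.94%.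

The neighbour flask was charged with 0.033 mol% of catalyst, with the other charges and the time as in the recipe. Its clock runs at 0.339 h⁻¹, which leaves 50.8% of the substrate after 2.0 h and puts target between 40.3% and 49.2%. The neighbour flask held more substrate, 52.0%, than target, 45.2%, or isomer, 2.72%.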